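Amounts of D stay near zero at first in the cold runs while L falls: the amber run holds 0 % of D at 5.00 d, with 95.7 % of L left.

| flask | L | Z | temperature | remark | time |
|---|---|---|---|---|---|
| amber | 1.2 M | 0.66 M | 10 °C | run made earlier |  |
| teal | 1.2 M | 2.6 M | 40 °C | run made earlier |  |
| green | 2.4 M | 1.32 M | 10 °C | run made earlier |  |
| Monday's | 1.2 M | 1.32 M | 40 °C |  | 5.0 d |
| Friday's | 1.2 M | 1.32 M |  | at 65 °C until 4.0 d, from then on at 15 °C | 5.0 d |
| Tuesday's | 1.2 M | 1.32 M | 15 °C |  | 5.0 d |
| Saturday's | 1.2 M | 1.32 M | 65 °C |  | 5.0 d |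

| run | time / d | D / % | L / % |
|---|---|---|---|
| amber | 2.00 | 0 | 98.9 |
| amber | 5.00 | 0 | 95.7 |
| amber | 12.0 | 0.2 | 94.3 |
| amber | 25.0 | 2.2 | 90.9 |
| teal | 0.833 | 7.9 | 81.1 |
| teal | 2.00 | 19.6 | 68.2 |
| teal | 4.00 | 35.4 | 52.3 |
| teal | 6.00 | 47.9 | 40.5 |
| green | 8.00 | 0.9 | 94.2 |
| green | 12.0 | 0.7 | 93.8 |
| green | 20.0 | 1.8 | 88.3 |
| green | 25.0 | 3.1 | 84.4 |

(readings scatter by 1 percentage point)

- the numbers in the tables scatter by 1 percentage point (one standard deviation)
- a reading or a percentage of D counts all its forms, free or not

1. the best flask by amount of D, in percent of the L charged; "all alike" if 1.5 percentage points covers them all (Monday's / Friday's / Tuesday's / Saturday's / all alike)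
2. amount of D at the end, in percent of the L charged, Monday's
3. amount of D at the end, in percent of the L charged, Friday's
4. amount of D at the end, in percent of the L charged, Tuesday's
5. amount of D at the end, in percent of the L charged, Saturday's

1. In the teal run, 12.3 % of the L charged is found neither as L nor as D around 2.00 d to 4.00 d. So the readings are taken to mean that L + Z enters a silent form and that D comes out of that form afterwards.

2. Two steps in a row start with the square of time: the fraction of L found as D is 0.5 times (time / clock) squared. Here the clock is one over the root of entry rate times exit rate. The entry is taken as pseudo-first-order in L, with its rate proportional to Z, and the charge of L stands nowhere in the clock. Doubt: from amber to green, L and Z double together, so these two runs do not separate them. This stays an assumption.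

3. Warm end, scaled to 1.32 M of Z: teal's first reading gives an entry rate of 0.128 d⁻¹. The growth of D over the silent amount gives an exit rate of 0.645 d⁻¹. The clock at 40 °C reads 3.48 d.

4. Cold end: amber and green pooled at 25.0 d give 3.53 % of D at 1.32 M of Z, so the clock at 10 °C reads 94.0 d. Doubt: these readings carry a scatter of 1 percentage point on 2.2 % and 3.1 %, and by then green has lost L down to 84.4 %. A curve bent by then makes this clock run long.

5. Tuesday's 15 °C lies 1/6 of the way from 10 °C to 40 °C. Joining the ends at that point, with the logarithm of the clock straight in temperature, gives 54.3 d, the lag clock of Tuesday's flask. Doubt: does the square law hold there? Its 5.0 d lies well below the clock, so it does. My estimate for Tuesday's is 0.424 %, on the low side.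

6. The forecast says Saturday's is best, with Monday's 22 %, Friday's 66 %, Tuesday's 0.6 % and Saturday's 72 %: “Tuesday's barely clears the lag”.

7. The flasks give Monday's 25.5 %, Friday's 55.6 %, Tuesday's 0.539 % and Saturday's 60.1 %, so Saturday's is best.

    L + Z ⇌ G (K = 0.110 M⁻¹, k = 1.54 × 10⁻⁶ M⁻¹ s⁻¹, Ea = 76.0 kJ mol⁻¹, ΔH = −65.0 kJ mol⁻¹)
    G → D (k = 1.34 × 10⁻⁵ s⁻¹, Ea = 105 kJ mol⁻¹)
    Q ⇌ D, rate k3*(cs3 - [D]) while solid is left; crystals form when [D] > cs3 (solubility = 0.680 M, k = 4.90 × 10⁻⁵ s⁻¹)
    G → E (k = 1.83 × 10⁻⁶ s⁻¹, Ea = 113 kJ mol⁻¹)
    (constants at 40 °C)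

In Tuesday's flask, the passing of L + Z into G ran from the start, with 21 % of its turnover up to the end done by 1.00 d. At the end, G stood at 5.78 % and L at 93.6 %, while G passed into D with a half-life of 20 d, longer than the 5.0 d of the flask. With the forward half-life of 53 d for L at the end, the clock comes to 46.6 d, shorter than 54.3 d, and the D of Tuesday's flask lies above my estimate. Saturday's flask ended with E at 10.3 %, and its D stood 12 points under the forecast.

A neighbour like Tuesday's with 0.72 M of L has the same Z, and the clock as reckoned holds no L, so the reckoning keeps 54.3 d and 0.424 % there. Computed, it gives 0.543 %, level with Tuesday's.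

The numbers in the tables were generated by integration with made-up constants.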